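## Retrosynthetic overview

1. The target is a 2,3-trans-3,4-trans fisetinidol unit (rings A, B, C) bonded from its C4 to C8 of 6-methyl-(+)-catechin (rings D, E, F). The lower flavan and its two stereocentres come from (+)-catechin, so only ring C and its three stereocentres have to be built.
2. Key disconnection: ring C is cut at C4a–C4 and at C2–C3. This gives an aryloxocarbenium ion (ring A–O1=C2–ring B, released from an O-aryl O-acetyl acetal) and the C3=C4 unit as an (E)-enol acetate already standing on C8 of ring D. The forward reaction is a formal [4+2] (oxa-Povarov) annulation under a chiral Brønsted acid.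
3. Enabling feature: O1 is an aryl ether oxygen on the benzylic C2, so O1=C2 can be an oxocarbenium ion that carries its own nucleophile (C4a of ring A, ortho to O1 and para to the C7 oxygen). C4 is benzylic to the 2,4,6-trioxygenated ring D, which stabilises the cation left at C4 when the oxygen-bearing C3 attacks C2.
4. Ring order: rings D, E, F come from catechin (C6 methyl and C8 side chain by halogenation and cross-coupling), rings A and B are brought in as simple arenes, and ring C is formed last in the key step. Deacetylation and global hydrogenolysis finish the route.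

Key step: step 10

Remark on the chemistry: flavan locants are used throughout; the upper unit carries rings A (benzo), B (catechol) and C (pyran), the lower unit rings D (benzo), E (catechol) and F (pyran). The target has the upper unit 2R,3S,4S and the lower unit 2R,3S.

The route is written for the catalyst enantiomer that gives the 2R series in ring C.

## Route

Step 1
Reactants: 1 (+)-catechin, (2R,3S)-2-(3,4-dihydroxyphenyl)chromane-3,5,7-triol
Product: 2 (2R,3S)-5,7-bis(benzyloxy)-2-[3,4-bis(benzyloxy)phenyl]chroman-3-ol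
Conditions: BnBr (4.4 equiv), K2CO3, DMF, 0 °C to rt, argon
Reagents that add atoms: benzyl bromide BrCc1ccccc1
Why: Williamson O-alkylation with the mild base K2CO3 should benzylate only the four phenols and leave the secondary 3-OH and both stereocentres untouched.

Step 2
Reactants: 2 (2R,3S)-5,7-bis(benzyloxy)-2-[3,4-bis(benzyloxy)phenyl]chroman-3-ol
Product: 3 (2R,3S)-3,5,7-tris(benzyloxy)-2-[3,4-bis(benzyloxy)phenyl]chromane
Conditions: NaH, BnBr, nBu4NI (5 mol %), DMF, 0 °C to rt
Reagents that add atoms: benzyl bromide BrCc1ccccc1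
Why: Williamson etherification of the remaining secondary alcohol through its sodium alkoxide should complete the protection without affecting C2 or C3.

Step 3
Reactants: 3 (2R,3S)-3,5,7-tris(benzyloxy)-2-[3,4-bis(benzyloxy)phenyl]chromane
Product: 4 (2R,3S)-3,5,7-tris(benzyloxy)-2-[3,4-bis(benzyloxy)phenyl]-8-bromochromane
Conditions: NBS (1.0 equiv), CH2Cl2, −78 °C to rt
Reagents that add atoms: N-bromosuccinimide O=C1CCC(=O)N1Br
Why: Electrophilic aromatic bromination of the phloroglucinol-type ring D should occur at C8, the more reactive of its two free positions in 5,7-di-O-benzyl flavan-3-ols, when one equivalent of NBS is used at low temperature.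

Step 4
Reactants: 4 (2R,3S)-3,5,7-tris(benzyloxy)-2-[3,4-bis(benzyloxy)phenyl]-8-bromochromane
Product: 5 (2R,3S)-3,5,7-tris(benzyloxy)-2-[3,4-bis(benzyloxy)phenyl]-8-bromo-6-iodochromane
Conditions: NIS (1.3 equiv), TFA (10 mol %), CH2Cl2/MeCN, 0 °C to rt, dark
Reagents that add atoms: N-iodosuccinimide O=C1CCC(=O)N1I
Why: Electrophilic aromatic iodination should take C6, the only free position left on the still tri-oxygenated ring D and more activated than any position of ring E, which gives two halogens of different reactivity.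

Step 5
Reactants: 5 (2R,3S)-3,5,7-tris(benzyloxy)-2-[3,4-bis(benzyloxy)phenyl]-8-bromo-6-iodochromane
Product: 6 (2R,3S)-3,5,7-tris(benzyloxy)-2-[3,4-bis(benzyloxy)phenyl]-8-bromo-6-methylchromane
Conditions: MeZnCl (1.5 equiv), Pd(PPh3)4 (5 mol %), THF, rt to 40 °C
Reagents that add atoms: methylzinc chloride C[Zn]Cl
Why: Negishi coupling should occur only at the C–I bond, because oxidative addition of zerovalent palladium to the aryl iodide is much faster than to the hindered, electron-rich aryl bromide at this temperature.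

Step 6
Reactants: 6 (2R,3S)-3,5,7-tris(benzyloxy)-2-[3,4-bis(benzyloxy)phenyl]-8-bromo-6-methylchromane; 7 (E)-1,2-bis(4,4,5,5-tetramethyl-1,3,2-dioxaborolan-2-yl)ethene (3 equiv)
Product: 8 2-{(E)-2-[(2R,3S)-3,5,7-tris(benzyloxy)-2-[3,4-bis(benzyloxy)phenyl]-6-methylchroman-8-yl]ethenyl}-4,4,5,5-tetramethyl-1,3,2-dioxaborolane
Conditions: Pd(OAc)2 (5 mol %), SPhos (10 mol %), K3PO4, THF/H2O (10:1), 60 °C
Reagents that add atoms: none
Why: Suzuki–Miyaura coupling of the di-ortho-substituted bromide with an excess of the bis-boronate should transfer one vinyl carbon with retention of the E geometry, the bulky electron-rich biarylphosphine being suited to hindered aryl bromides and the excess of 7 suppressing a second coupling.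

Step 7
Reactants: 8 2-{(E)-2-[(2R,3S)-3,5,7-tris(benzyloxy)-2-[3,4-bis(benzyloxy)phenyl]-6-methylchroman-8-yl]ethenyl}-4,4,5,5-tetramethyl-1,3,2-dioxaborolane
Product: 9 potassium trifluoro{(E)-2-[(2R,3S)-3,5,7-tris(benzyloxy)-2-[3,4-bis(benzyloxy)phenyl]-6-methylchroman-8-yl]ethenyl}borate
Conditions: KHF2 (aq, 4.5 equiv), MeOH/THF, rt
Reagents that add atoms: potassium hydrogen difluoride F.[F-].[K+]
Why: Ligand exchange at boron with KHF2 should give the air-stable alkenyltrifluoroborate, the form of boron reagent suited to the following oxidative C–O coupling, without touching the alkene geometry.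

Step 8
Reactants: 9 potassium trifluoro{(E)-2-[(2R,3S)-3,5,7-tris(benzyloxy)-2-[3,4-bis(benzyloxy)phenyl]-6-methylchroman-8-yl]ethenyl}borate
Product: 10 (E)-2-[(2R,3S)-3,5,7-tris(benzyloxy)-2-[3,4-bis(benzyloxy)phenyl]-6-methylchroman-8-yl]ethenyl acetate
Conditions: AcOH (3 equiv), CuBr (10 mol %), DMAP, 4 Å MS, O2 (1 atm), MeCN, 40 °C
Reagents that add atoms: acetic acid CC(=O)O
Why: Copper-catalysed oxidative Chan–Lam-type C–O coupling of an alkenyltrifluoroborate with a carboxylic acid should give the enol ester with retention of the E geometry.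

Step 9
Reactants: 11 3,4-bis(benzyloxy)benzaldehyde; 12 3-(benzyloxy)phenol
Product: 14 [3-(benzyloxy)phenoxy][3,4-bis(benzyloxy)phenyl]methyl acetate (racemic), via chloro[3,4-bis(benzyloxy)phenyl]methyl acetate 13 (not isolated)
Conditions: AcCl (1.0 equiv), ZnCl2 (2 mol %), CH2Cl2, −10 °C to rt; solution then added to 12, Cs2CO3, MeCN, 0 °C to rt; filtration through basic alumina
Reagents that add atoms: acetyl chloride CC(Cl)=O
Why: ZnCl2-catalysed addition of the acyl chloride to the aldehyde should give the 1-chloroalkyl ester, whose benzylic chloride should then be displaced by the phenoxide at oxygen (Williamson-type alkylation as used for acyloxyalkyl aryl ethers), the new acetal centre being racemic and of no consequence because it is ionised in the next step.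

Step 10
Reactants: 10 (E)-2-[(2R,3S)-3,5,7-tris(benzyloxy)-2-[3,4-bis(benzyloxy)phenyl]-6-methylchroman-8-yl]ethenyl acetate; 14 [3-(benzyloxy)phenoxy][3,4-bis(benzyloxy)phenyl]methyl acetate (1.5 equiv)
Product: 17 (2R,3S,4S)-7-(benzyloxy)-2-[3,4-bis(benzyloxy)phenyl]-4-[(2R,3S)-3,5,7-tris(benzyloxy)-2-[3,4-bis(benzyloxy)phenyl]-6-methylchroman-8-yl]chroman-3-yl acetate, via aryloxocarbenium ion 15 (not isolated), via benzylic cation 16 (not isolated)
Conditions: imidodiphosphorimidate Brønsted acid (IDPi; two 3,3'-diaryl-BINOL units on a P–N–P core, N-triflyl groups; 5 mol %; the enantiomer that gives 2R in ring C), 4 Å MS, CH2Cl2/toluene, −50 °C, slow addition of 14 to 10; Et3N quench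
Reagents that add atoms: none
Why: Proposed new method: the chiral acid should ionise 14 by loss of acetic acid (the only productive ionisation, since the aryloxy oxygen is the better donor and acetate the better leaving group) to the E-aryloxocarbenium ion 15, held as a contact ion pair with the chiral anion; the alkene of 10 should attack C2 of 15 through its acetoxy-bearing carbon (Prins-type addition) to give the benzylic cation 16, which ring A then captures. The closest known reaction types are the Lewis-acid-promoted oxa-Povarov reaction of aryloxocarbenium ions with styrenes (formal inverse-electron-demand [4+2] cycloaddition giving 2,4-cis-chromans) and additions of styrenes and other π-nucleophiles to oxocarbenium ions paired with chiral imidodiphosphorimidate anions; new are their combination and the enol ester as the alkene. Ring C is closed in the second bond formation by intramolecular Friedel–Crafts alkylation, a six-membered closure of C4a onto the exocyclic cationic C4 through a chair-like transition state. The configuration at C2 (R) is set by the chiral anion, which shields one face of the oxocarbenium ion; C3 (S) follows from the E geometries of both partners and the exo placement of the acetoxy group in the compact endo-aryl arrangement known from Povarov reactions of E-β-substituted styrenes; C4 (S) is set in the ring closure, in which the aryl groups at C2 and C4 and the acetoxy group at C3 all become equatorial (2,3-trans-3,4-trans), an outcome that reversible acetoxonium formation across C3/C4 can only reinforce. The step needs regioselectivity in the first bond, secured by the 2,4,6-trioxygenated ring D, which stabilises the cation at C4 far better than the acetoxy group could stabilise the alternative; it needs regioselectivity in the closure, secured by the C7 benzyloxy group of ring A, which activates the para position C4a over the hindered position between the two oxygens and over ring B; and it needs chemoselectivity for the alkene, secured by the fully substituted ring D. The remote (2R,3S) centres of the lower unit are expected to add only a small matched or mismatched bias to the catalyst control.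

Step 11
Reactants: 17 (2R,3S,4S)-7-(benzyloxy)-2-[3,4-bis(benzyloxy)phenyl]-4-[(2R,3S)-3,5,7-tris(benzyloxy)-2-[3,4-bis(benzyloxy)phenyl]-6-methylchroman-8-yl]chroman-3-yl acetate
Product: 18 (2R,3S,4S)-7-(benzyloxy)-2-[3,4-bis(benzyloxy)phenyl]-4-[(2R,3S)-3,5,7-tris(benzyloxy)-2-[3,4-bis(benzyloxy)phenyl]-6-methylchroman-8-yl]chroman-3-ol
Conditions: K2CO3 (0.5 equiv), MeOH/THF (1:1), rt
Reagents that add atoms: none
Why: Base-catalysed transesterification (Zemplén-type methanolysis) should remove the secondary acetate while the eight benzyl ethers and all stereocentres, none of which is base-labile in the fully etherified compound, remain unchanged.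

Step 12
Reactants: 18 (2R,3S,4S)-7-(benzyloxy)-2-[3,4-bis(benzyloxy)phenyl]-4-[(2R,3S)-3,5,7-tris(benzyloxy)-2-[3,4-bis(benzyloxy)phenyl]-6-methylchroman-8-yl]chroman-3-ol
Product: 19 (2R,3S,4S)-2-(3,4-dihydroxyphenyl)-4-[(2R,3S)-2-(3,4-dihydroxyphenyl)-3,5,7-trihydroxy-6-methylchroman-8-yl]chromane-3,7-diol (CNP0288113.1)
Conditions: H2 (1 atm), Pd(OH)2/C (20 wt %), THF/MeOH (1:1), rt; filtration, lyophilisation
Reagents that add atoms: none
Why: Catalytic hydrogenolysis should cleave the seven aryl benzyl ethers and the one alkyl benzyl ether under neutral conditions that are standard for benzylated oligomeric flavan-3-ols and should leave the interflavan bond and the five stereocentres untouched.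

## Compound list

1 | (+)-catechin, (2R,3S)-2-(3,4-dihydroxyphenyl)chromane-3,5,7-triol | Oc1cc(O)c2c(c1)O[C@H](c1ccc(O)c(O)c1)[C@@H](O)C2 | starting material
2 | (2R,3S)-5,7-bis(benzyloxy)-2-[3,4-bis(benzyloxy)phenyl]chroman-3-ol | O(Cc1ccccc1)c1cc(OCc2ccccc2)c2c(c1)O[C@H](c1ccc(OCc3ccccc3)c(OCc3ccccc3)c1)[C@@H](O)C2 | intermediate
3 | (2R,3S)-3,5,7-tris(benzyloxy)-2-[3,4-bis(benzyloxy)phenyl]chromane | O(Cc1ccccc1)c1cc(OCc2ccccc2)c2c(c1)O[C@H](c1ccc(OCc3ccccc3)c(OCc3ccccc3)c1)[C@@H](OCc1ccccc1)C2 | intermediate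
4 | (2R,3S)-3,5,7-tris(benzyloxy)-2-[3,4-bis(benzyloxy)phenyl]-8-bromochromane | O(Cc1ccccc1)c1cc(OCc2ccccc2)c2c(c1Br)O[C@H](c1ccc(OCc3ccccc3)c(OCc3ccccc3)c1)[C@@H](OCc1ccccc1)C2 | intermediate
5 | (2R,3S)-3,5,7-tris(benzyloxy)-2-[3,4-bis(benzyloxy)phenyl]-8-bromo-6-iodochromane | O(Cc1ccccc1)c1c(I)c(OCc2ccccc2)c2c(c1Br)O[C@H](c1ccc(OCc3ccccc3)c(OCc3ccccc3)c1)[C@@H](OCc1ccccc1)C2 | intermediate
6 | (2R,3S)-3,5,7-tris(benzyloxy)-2-[3,4-bis(benzyloxy)phenyl]-8-bromo-6-methylchromane | O(Cc1ccccc1)c1c(C)c(OCc2ccccc2)c2c(c1Br)O[C@H](c1ccc(OCc3ccccc3)c(OCc3ccccc3)c1)[C@@H](OCc1ccccc1)C2 | intermediate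
7 | (E)-1,2-bis(4,4,5,5-tetramethyl-1,3,2-dioxaborolan-2-yl)ethene | CC1(C)OB(/C=C/B2OC(C)(C)C(C)(C)O2)OC1(C)C | starting material
8 | 2-{(E)-2-[(2R,3S)-3,5,7-tris(benzyloxy)-2-[3,4-bis(benzyloxy)phenyl]-6-methylchroman-8-yl]ethenyl}-4,4,5,5-tetramethyl-1,3,2-dioxaborolane | O(Cc1ccccc1)c1c(C)c(OCc2ccccc2)c2c(c1/C=C/B1OC(C)(C)C(C)(C)O1)O[C@H](c1ccc(OCc3ccccc3)c(OCc3ccccc3)c1)[C@@H](OCc1ccccc1)C2 | intermediate
9 | potassium trifluoro{(E)-2-[(2R,3S)-3,5,7-tris(benzyloxy)-2-[3,4-bis(benzyloxy)phenyl]-6-methylchroman-8-yl]ethenyl}borate | O(Cc1ccccc1)c1c(C)c(OCc2ccccc2)c2c(c1/C=C/[B-](F)(F)F)O[C@H](c1ccc(OCc3ccccc3)c(OCc3ccccc3)c1)[C@@H](OCc1ccccc1)C2.[K+] | intermediate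
10 | (E)-2-[(2R,3S)-3,5,7-tris(benzyloxy)-2-[3,4-bis(benzyloxy)phenyl]-6-methylchroman-8-yl]ethenyl acetate | O(Cc1ccccc1)c1c(C)c(OCc2ccccc2)c2c(c1/C=C/OC(C)=O)O[C@H](c1ccc(OCc3ccccc3)c(OCc3ccccc3)c1)[C@@H](OCc1ccccc1)C2 | intermediate
11 | 3,4-bis(benzyloxy)benzaldehyde | O=Cc1ccc(OCc2ccccc2)c(OCc2ccccc2)c1 | starting material
12 | 3-(benzyloxy)phenol | Oc1cccc(OCc2ccccc2)c1 | starting material
13 | chloro[3,4-bis(benzyloxy)phenyl]methyl acetate (racemic) | CC(=O)OC(Cl)c1ccc(OCc2ccccc2)c(OCc2ccccc2)c1 | intermediate (not isolated)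
14 | [3-(benzyloxy)phenoxy][3,4-bis(benzyloxy)phenyl]methyl acetate (racemic) | CC(=O)OC(Oc1cccc(OCc2ccccc2)c1)c1ccc(OCc2ccccc2)c(OCc2ccccc2)c1 | intermediate
15 | (E)-[3-(benzyloxy)phenyl][3,4-bis(benzyloxy)benzylidene]oxonium ion, paired with the catalyst anion | O(Cc1ccccc1)c1cccc(c1)/[O+]=C/c1ccc(OCc2ccccc2)c(OCc2ccccc2)c1 | intermediate (not isolated)
16 | open-chain C4 benzylic cation after C2–C3 bond formation, C2 and C3 configured as in 17 | O(Cc1ccccc1)c1cccc(c1)O[C@H](c1ccc(OCc2ccccc2)c(OCc2ccccc2)c1)[C@@H](OC(C)=O)[CH+]c1c(OCc2ccccc2)c(C)c(OCc2ccccc2)c2c1O[C@H](c1ccc(OCc3ccccc3)c(OCc3ccccc3)c1)[C@@H](OCc1ccccc1)C2 | intermediate (not isolated)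
17 | (2R,3S,4S)-7-(benzyloxy)-2-[3,4-bis(benzyloxy)phenyl]-4-[(2R,3S)-3,5,7-tris(benzyloxy)-2-[3,4-bis(benzyloxy)phenyl]-6-methylchroman-8-yl]chroman-3-yl acetate | Cc1c(OCc5ccccc5)c2c(c([C@@H]3c4ccc(OCc5ccccc5)cc4O[C@H](c4ccc(OCc5ccccc5)c(OCc5ccccc5)c4)[C@H]3OC(C)=O)c1OCc1ccccc1)O[C@H](c1ccc(OCc3ccccc3)c(OCc3ccccc3)c1)[C@@H](OCc1ccccc1)C2 | intermediate
18 | (2R,3S,4S)-7-(benzyloxy)-2-[3,4-bis(benzyloxy)phenyl]-4-[(2R,3S)-3,5,7-tris(benzyloxy)-2-[3,4-bis(benzyloxy)phenyl]-6-methylchroman-8-yl]chroman-3-ol | Cc1c(OCc5ccccc5)c2c(c([C@@H]3c4ccc(OCc5ccccc5)cc4O[C@H](c4ccc(OCc5ccccc5)c(OCc5ccccc5)c4)[C@H]3O)c1OCc1ccccc1)O[C@H](c1ccc(OCc3ccccc3)c(OCc3ccccc3)c1)[C@@H](OCc1ccccc1)C2 | intermediate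
19 | (2R,3S,4S)-2-(3,4-dihydroxyphenyl)-4-[(2R,3S)-2-(3,4-dihydroxyphenyl)-3,5,7-trihydroxy-6-methylchroman-8-yl]chromane-3,7-diol | Cc1c(O)c2c(c([C@@H]3c4ccc(O)cc4O[C@H](c4ccc(O)c(O)c4)[C@H]3O)c1O)O[C@H](c1ccc(O)c(O)c1)[C@@H](O)C2 | target

## Step count and risks

Total step count: 12. Longest linear sequence: 11 steps (steps 1 to 8, then 10, 11 and 12); step 9 is the one-step side branch.

Steps most likely to fail:

**Step 10 (Proposed new method).** The chiral anion may not discriminate the faces of the large ion pair well enough, or may be mismatched with the remote centres of the lower unit. The cation may also be intercepted by ring B in a five-membered closure, or the enol acetate may oligomerise under the acid. The fallback uses known chemistry and a different bond set: the C4–C8 interflavan bond is made by the classical flavan-4-yl cation coupling. It sets out from 6. Bromine–lithium exchange (n-BuLi, THF, −78 °C) and protonation (MeOH) would give (2R,3S)-3,5,7-tris(benzyloxy)-2-[3,4-bis(benzyloxy)phenyl]-6-methylchromane F1, whose only free position on ring D is C8. The upper unit would come from commercial (2R,3R)-fustin (natural 2,3-trans-3,7,3',4'-tetrahydroxyflavanone). Benzylation (BnBr, K2CO3, DMF, 0 °C) would give (2R,3R)-7-(benzyloxy)-2-[3,4-bis(benzyloxy)phenyl]-3-hydroxychroman-4-one F2. Reduction (NaBH4, THF/MeOH, 0 °C) would give (2R,3S,4R)-7-(benzyloxy)-2-[3,4-bis(benzyloxy)phenyl]chromane-3,4-diol F3. Ionisation of F3 at C4 (TMSOTf, CH2Cl2, −78 °C) in the presence of an excess of F1 should give 18 directly, because in this established Friedel–Crafts coupling the nucleophile adds anti to the 3-OH of the 2,3-trans cation (3,4-trans product). The route is rejoined at 18 and step 12 follows.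

**Step 9.** The addition of acetyl chloride to the electron-rich aldehyde may stop at an unfavourable equilibrium, the phenoxide may attack the ester carbonyl instead of the benzylic carbon, and the product may ionise and hydrolyse on handling. In the fallback the acetal carbon is built at the carboxylic acid oxidation level and the acetoxy group is introduced by oxidative decarboxylation. It sets out from 11. Addition of the trichloromethyl anion (CHCl3, DBU, 0 °C) would give 1-[3,4-bis(benzyloxy)phenyl]-2,2,2-trichloroethanol F4. Jocic–Reeve reaction of F4 with 12 (NaOH, DME/H2O) would give 2-[3-(benzyloxy)phenoxy]-2-[3,4-bis(benzyloxy)phenyl]acetic acid F5. Oxidative decarboxylation of F5 (Pb(OAc)4, pyridine, CH2Cl2) should give 14, where the route is rejoined.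

**Step 8.** Protodeboronation or oxidative homocoupling of the electron-rich, di-ortho-substituted alkenylborate may outrun C–O bond formation, and the enol ester may hydrolyse. In the fallback the C–O bond is made by O-acylation of an enol instead of by C–O coupling. It sets out from 8. Oxidation of the C–B bond (NaBO3·4H2O, THF/H2O) would give 2-[(2R,3S)-3,5,7-tris(benzyloxy)-2-[3,4-bis(benzyloxy)phenyl]-6-methylchroman-8-yl]acetaldehyde F6. Enol acetylation (Ac2O, KOAc, 100 °C) should give 10 as the major isomer, because the two ortho substituents of ring D disfavour the Z form; the minor Z isomer would be removed by chromatography. The route is rejoined at 10.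

Further compounds
F1 | step 10 | (2R,3S)-3,5,7-tris(benzyloxy)-2-[3,4-bis(benzyloxy)phenyl]-6-methylchromane | O(Cc1ccccc1)c1c(C)c(OCc2ccccc2)c2c(c1)O[C@H](c1ccc(OCc3ccccc3)c(OCc3ccccc3)c1)[C@@H](OCc1ccccc1)C2
F2 | step 10 | (2R,3R)-7-(benzyloxy)-2-[3,4-bis(benzyloxy)phenyl]-3-hydroxychroman-4-one | O=C1c2ccc(OCc3ccccc3)cc2O[C@H](c2ccc(OCc3ccccc3)c(OCc3ccccc3)c2)[C@H]1O
F3 | step 10 | (2R,3S,4R)-7-(benzyloxy)-2-[3,4-bis(benzyloxy)phenyl]chromane-3,4-diol | O[C@@H]1c2ccc(OCc3ccccc3)cc2O[C@H](c2ccc(OCc3ccccc3)c(OCc3ccccc3)c2)[C@H]1O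
F4 | step 9 | 1-[3,4-bis(benzyloxy)phenyl]-2,2,2-trichloroethanol (racemic) | OC(c1ccc(OCc2ccccc2)c(OCc2ccccc2)c1)C(Cl)(Cl)Cl
F5 | step 9 | 2-[3-(benzyloxy)phenoxy]-2-[3,4-bis(benzyloxy)phenyl]acetic acid (racemic) | OC(=O)C(Oc1cccc(OCc2ccccc2)c1)c1ccc(OCc2ccccc2)c(OCc2ccccc2)c1
F6 | step 8 | 2-[(2R,3S)-3,5,7-tris(benzyloxy)-2-[3,4-bis(benzyloxy)phenyl]-6-methylchroman-8-yl]acetaldehyde | O(Cc1ccccc1)c1c(C)c(OCc2ccccc2)c2c(c1CC=O)O[C@H](c1ccc(OCc3ccccc3)c(OCc3ccccc3)c1)[C@@H](OCc1ccccc1)C2
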